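Ring C of the flavone is cut at C3–C4: its O1–C2(aryl)=C3H–C4(=O) unit, three carbons with an oxygen function at each end, is the open form of a 3,5-diarylisoxazole. A single [3+2] cycloaddition of a ring A nitrile oxide to the ring B arylacetylene forms the C3–C4 bond and a C–O bond at C2, closes the isoxazole and fixes both termini at the carbonyl oxidation level without enolate acylation of a hindered aryl ketone. The dipole comes from the oxime of 2-(benzyloxy)-3,4,6-trimethoxybenzaldehyde by direct oxidation in the flask, which spares the electron-rich ring from electrophilic chlorine; the benzyl ether marks the future O1, the ortho methyl ether the future C5 hydroxyl. The partner is 1-ethynyl-2,3,4,5-tetramethoxybenzene.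

Key step: step 10

Remark: 1 and 10 are taken as purchasable; oxime 9 is drawn as its E isomer, although either isomer is dehydrogenated to the same nitrile oxide.

Step 1
Reactants: 1 2-hydroxy-4,6-dimethoxybenzaldehyde
Product: 2 2-(benzyloxy)-4,6-dimethoxybenzaldehyde
Conditions: BnBr, K2CO3, DMF, 60 °C
Reagents that add atoms: benzyl bromide, BrCc1ccccc1
Why: Williamson etherification of the phenoxide with benzyl bromide is expected to be clean once carbonate has broken the hydrogen bond to the aldehyde, and it tags this oxygen so that it stays distinguishable from the hydroxyl created in step 2.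

Step 2
Reactants: 2 2-(benzyloxy)-4,6-dimethoxybenzaldehyde
Product: 4 2-(benzyloxy)-4,6-dimethoxyphenol, via aryl formate 3 (not isolated)
Conditions: mCPBA, CH2Cl2, 0 °C → rt; Na2SO3 wash; then K2CO3 (cat.), MeOH, rt, N2
Reagents that add atoms: mCPBA (3-chloroperoxybenzoic acid), OOC(=O)c1cccc(Cl)c1
Why: Baeyer–Villiger oxidation of an aldehyde on a ring carrying three alkoxy donors proceeds by aryl migration (the Dakin-type outcome) to formate 3, and base-catalysed methanolysis of that formate then releases the phenol without touching the ethers.

Step 3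
Reactants: 4 2-(benzyloxy)-4,6-dimethoxyphenol
Product: 5 1-(benzyloxy)-2,3,5-trimethoxybenzene
Conditions: MeI, K2CO3, DMF, rt
Reagents that add atoms: iodomethane, CI
Why: SN2 O-methylation of the phenoxide (Williamson etherification) is reliable even for a phenol flanked by two alkoxy groups and turns the former formyl-bearing carbon into the methoxy-bearing carbon that becomes C8 of the flavone.

Step 4
Reactants: 5 1-(benzyloxy)-2,3,5-trimethoxybenzene
Product: 6 2,3,5-trimethoxyphenol
Conditions: H2 (1 atm), 10% Pd/C, EtOAc–MeOH, rt
Reagents that add atoms: none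
Why: Catalytic hydrogenolysis cleaves only the benzylic C–O bond, leaves the three aryl methyl ethers untouched and uncovers a hydroxyl that has exactly one free ortho carbon.

Step 5
Reactants: 6 2,3,5-trimethoxyphenol
Product: 7 2-hydroxy-3,4,6-trimethoxybenzaldehyde
Conditions: MgCl2 (anhydrous), Et3N, (CH2O)n, MeCN, reflux; then 1 M HCl
Reagents that add atoms: paraformaldehyde (as formaldehyde), C=O
Why: In the magnesium phenoxide ortho-formylation (Casnati–Skattebøl reaction) formaldehyde is delivered within a magnesium chelate to the carbon next to the phenoxide oxygen and the benzylic alkoxide is then oxidised by hydride transfer to a second formaldehyde, and because the other ortho carbon carries a methoxy group only the carbon between the hydroxyl and the C5 methoxy group can react.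

Step 6
Reactants: 7 2-hydroxy-3,4,6-trimethoxybenzaldehyde
Product: 8 2-(benzyloxy)-3,4,6-trimethoxybenzaldehyde
Conditions: BnBr, K2CO3, DMF, 60 °C
Reagents that add atoms: benzyl bromide, BrCc1ccccc1
Why: Williamson etherification gives the oxygen that is to become O1 a group removable by hydrogenolysis, keeps it distinct from the methyl ether at the other ortho position (the future C5 oxygen) and prevents an ortho-hydroxy nitrile oxide from cyclising on itself later.

Step 7
Reactants: 8 2-(benzyloxy)-3,4,6-trimethoxybenzaldehyde
Product: 9 (E)-2-(benzyloxy)-3,4,6-trimethoxybenzaldehyde oxime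
Conditions: NH2OH·HCl, NaOAc, EtOH–H2O, 70 °C
Reagents that add atoms: hydroxylamine hydrochloride, Cl.NO
Why: Condensation of the aldehyde with hydroxylamine (oxime formation) goes to completion in buffered hot ethanol even for a 2,6-dialkoxybenzaldehyde and should give mainly the E oxime, whose geometry is of no consequence for the oxidation that follows.

Step 8
Reactants: 10 1,2,3,4-tetramethoxybenzene
Product: 11 2,3,4,5-tetramethoxybenzaldehyde
Conditions: Cl2CHOMe, TiCl4, CH2Cl2, 0 °C; then H2O
Reagents that add atoms: dichloromethyl methyl ether, COC(Cl)Cl; water, O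
Why: Rieche formylation, a Friedel–Crafts reaction with the oxocarbenium ion formed from dichloromethyl methyl ether and TiCl4, attacks one of the two symmetry-equivalent free ring positions, so only one aldehyde can result after hydrolytic work-up.

Step 9
Reactants: 11 2,3,4,5-tetramethoxybenzaldehyde
Product: 12 1-ethynyl-2,3,4,5-tetramethoxybenzene
Conditions: MeC(O)C(N2)P(O)(OMe)2, K2CO3, MeOH, 0 °C → rt
Reagents that add atoms: dimethyl (1-diazo-2-oxopropyl)phosphonate, CC(=O)C(=[N+]=[N-])P(=O)(OC)OC
Why: In the Seyferth–Gilbert homologation in its Ohira–Bestmann form, methanolysis releases the anion of dimethyl (diazomethyl)phosphonate, which olefinates the non-enolisable aldehyde, loses N2 and gives the terminal alkyne by 1,2-hydride shift of the alkylidene carbene under mild carbonate conditions.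

Step 10
Reactants: 9 (E)-2-(benzyloxy)-3,4,6-trimethoxybenzaldehyde oxime; 12 1-ethynyl-2,3,4,5-tetramethoxybenzene
Product: 14 3-[2-(benzyloxy)-3,4,6-trimethoxyphenyl]-5-(2,3,4,5-tetramethoxyphenyl)isoxazole, via nitrile oxide 13 (not isolated)
Conditions: PhI(OAc)2 (1.1 equiv), TFA (cat.), MeOH, 0 °C → rt, then 50 °C
Reagents that add atoms: none
Why: (Diacetoxyiodo)benzene dehydrogenates aldoxime 9 (ligand exchange at trivalent iodine, then loss of PhI and AcOH) to nitrile oxide 13, which undergoes a concerted, asynchronous Huisgen [3+2] cycloaddition with the C≡C bond of 12. The closest known reaction type is the nitrile oxide–terminal alkyne cycloaddition to 3,5-disubstituted isoxazoles with oxidative generation of the dipole from an aldoxime in the flask. The isoxazole ring is closed by the intermolecular cycloaddition itself, a (3+2) annulation in which the C–C bond (future C3–C4) and the O–C bond at the future C2 form in one transition state, so no separate endo or exo ring closure is involved. No stereocentre is created, since both new ring atoms end up sp2. The step needs regioselectivity for the 3,5-isomer, which the terminal alkyne secures: the nitrile oxide carbon, crowded by its two ortho alkoxy groups, bonds to the unsubstituted terminus and the oxygen to the aryl-bearing carbon, in line with the usual frontier orbital preference. It also needs the dipole to outlive a slow cycloaddition, which the two ortho substituents secure by blocking dimerisation to the furoxan, while direct oxidation of the oxime keeps electrophilic chlorine away from the free ring position between two methoxy groups that a hydroximoyl chloride preparation would expose.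

Step 11
Reactants: 14 3-[2-(benzyloxy)-3,4,6-trimethoxyphenyl]-5-(2,3,4,5-tetramethoxyphenyl)isoxazole
Product: 16 5,7,8-trimethoxy-2-(2,3,4,5-tetramethoxyphenyl)-4H-chromen-4-one, via enaminone 15 (not isolated)
Conditions: H2 (1–3 atm), 10% Pd/C, EtOAc–EtOH, rt; filter; then 6 M aq. HCl, EtOH, 80 °C
Reagents that add atoms: water, O
Why: Heterogeneous hydrogenolysis should cleave both the weak isoxazole N–O bond and the benzyl ether to give the phenolic β-enaminone 15, which in hot aqueous acid is hydrolysed at the enamine carbon and cyclodehydrates through the C8a phenol oxygen onto the ring B carbonyl (the ring closure that ends a Baker–Venkataraman flavone synthesis), so that nitrogen leaves as ammonium, the former isoxazole oxygen as water and the C4 carbonyl oxygen is taken from water.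

Step 12
Reactants: 16 5,7,8-trimethoxy-2-(2,3,4,5-tetramethoxyphenyl)-4H-chromen-4-one
Product: 17 5-hydroxy-7,8-dimethoxy-2-(2,3,4,5-tetramethoxyphenyl)-4H-chromen-4-one (CNP0509136.0)
Conditions: BCl3 (1.5 equiv), CH2Cl2, −78 → 0 °C; then H2O
Reagents that add atoms: none
Why: Boron trichloride chelates between the C4 carbonyl and the peri C5 methoxy oxygen, so chloride removes only that methyl group (chelation-directed Lewis acid ether cleavage) while the six non-chelating methyl ethers and ring C stay intact at low temperature.

Compound list
1 | 2-hydroxy-4,6-dimethoxybenzaldehyde | COc1cc(O)c(C=O)c(OC)c1 | starting material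
2 | 2-(benzyloxy)-4,6-dimethoxybenzaldehyde | COc1cc(OCc2ccccc2)c(C=O)c(OC)c1 | intermediate
3 | 2-(benzyloxy)-4,6-dimethoxyphenyl formate | COc1cc(OCc2ccccc2)c(OC=O)c(OC)c1 | intermediate
4 | 2-(benzyloxy)-4,6-dimethoxyphenol | COc1cc(OCc2ccccc2)c(O)c(OC)c1 | intermediate
5 | 1-(benzyloxy)-2,3,5-trimethoxybenzene | COc1cc(OCc2ccccc2)c(OC)c(OC)c1 | intermediate
6 | 2,3,5-trimethoxyphenol | COc1cc(O)c(OC)c(OC)c1 | intermediate
7 | 2-hydroxy-3,4,6-trimethoxybenzaldehyde | COc1cc(OC)c(OC)c(O)c1C=O | intermediate
8 | 2-(benzyloxy)-3,4,6-trimethoxybenzaldehyde | COc1cc(OC)c(OC)c(OCc2ccccc2)c1C=O | intermediate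
9 | (E)-2-(benzyloxy)-3,4,6-trimethoxybenzaldehyde oxime | COc1cc(OC)c(OC)c(OCc2ccccc2)c1/C=N/O | intermediate
10 | 1,2,3,4-tetramethoxybenzene | COc1ccc(OC)c(OC)c1OC | starting material
11 | 2,3,4,5-tetramethoxybenzaldehyde | COc1cc(C=O)c(OC)c(OC)c1OC | intermediate
12 | 1-ethynyl-2,3,4,5-tetramethoxybenzene | C#Cc1cc(OC)c(OC)c(OC)c1OC | intermediate
13 | 2-(benzyloxy)-3,4,6-trimethoxybenzonitrile oxide | COc1cc(OC)c(C#[N+][O-])c(OCc2ccccc2)c1OC | intermediate
14 | 3-[2-(benzyloxy)-3,4,6-trimethoxyphenyl]-5-(2,3,4,5-tetramethoxyphenyl)isoxazole | COc1cc(-c2cc(-c3c(OCc4ccccc4)c(OC)c(OC)cc3OC)no2)c(OC)c(OC)c1OC | intermediate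
15 | (Z)-3-amino-3-(2-hydroxy-3,4,6-trimethoxyphenyl)-1-(2,3,4,5-tetramethoxyphenyl)prop-2-en-1-one | COc1cc(OC)c(/C(N)=C/C(=O)c2cc(OC)c(OC)c(OC)c2OC)c(O)c1OC | intermediate
16 | 5,7,8-trimethoxy-2-(2,3,4,5-tetramethoxyphenyl)-4H-chromen-4-one | COc1cc(-c2cc(=O)c3c(OC)cc(OC)c(OC)c3o2)c(OC)c(OC)c1OC | intermediate
17 | 5-hydroxy-7,8-dimethoxy-2-(2,3,4,5-tetramethoxyphenyl)-4H-chromen-4-one | COc1cc(-c2cc(=O)c3c(O)cc(OC)c(OC)c3o2)c(OC)c(OC)c1OC | target

Total step count: 12. Longest linear sequence: 10 steps (steps 1–7, then 10, 11 and 12); steps 8 and 9 form the two-step side branch to the alkyne.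

Steps most likely to fail

Step 10 (key step). The cycloaddition between a doubly ortho-substituted dipole and an ortho-substituted arylalkyne may be slow. The nitrile oxide could then be lost to rearrangement into the isocyanate on warming, or to addition of methanol or acetic acid. The fallback sets out from aldehyde 11. Wittig methylenation (Ph3PCH3Br, KOtBu, THF) should give 1-ethenyl-2,3,4,5-tetramethoxybenzene F1, a styrene that is a better dipolarophile than the alkyne. Nitrile oxide 13, preformed from 9 with PhI(OAc)2 before the alkene is added, should add with the same orientation to give racemic 3-[2-(benzyloxy)-3,4,6-trimethoxyphenyl]-5-(2,3,4,5-tetramethoxyphenyl)-4,5-dihydroisoxazole F2. Dehydrogenation with MnO2 in hot toluene comes back to the route at isoxazole 14.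

Step 11. Hydrogenolysis may stop after loss of the benzyl group, because the N–O bond of the tetra-ortho-substituted diarylisoxazole reaches the palladium surface poorly, or the enaminone may be reduced further on forcing. The fallback sets out from 14. Homogeneous reductive N–O cleavage with Mo(CO)6 in MeCN–H2O at reflux should give (Z)-3-amino-3-[2-(benzyloxy)-3,4,6-trimethoxyphenyl]-1-(2,3,4,5-tetramethoxyphenyl)prop-2-en-1-one F3. Hydrogenolysis of its benzyl ether alone (H2, 10% Pd/C, EtOAc) comes back to the route at enaminone 15, which is closed with acid as in step 11.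

Step 5. The neighbouring methoxy group may tie up magnesium and slow the formylation, so that the electron-rich phenol is lost to air oxidation or to condensation with formaldehyde on long heating. The fallback sets out from phenol 6. Templated ortho-hydroxymethylation with PhB(OH)2 and (CH2O)n (cat. EtCO2H, toluene, reflux with water removal) should give 5,7,8-trimethoxy-2-phenyl-4H-1,3,2-benzodioxaborine F4, again only at the single free ortho carbon. Exchange with propane-1,3-diol should free 2-(hydroxymethyl)-3,5,6-trimethoxyphenol F5. Oxidation of the benzylic alcohol with MnO2 in CH2Cl2 comes back to the route at aldehyde 7.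

Further compounds
F1 | step 10 | 1-ethenyl-2,3,4,5-tetramethoxybenzene | C=Cc1cc(OC)c(OC)c(OC)c1OC
F2 | step 10 | 3-[2-(benzyloxy)-3,4,6-trimethoxyphenyl]-5-(2,3,4,5-tetramethoxyphenyl)-4,5-dihydroisoxazole (racemic) | COc1cc(C2CC(c3c(OCc4ccccc4)c(OC)c(OC)cc3OC)=NO2)c(OC)c(OC)c1OC
F3 | step 11 | (Z)-3-amino-3-[2-(benzyloxy)-3,4,6-trimethoxyphenyl]-1-(2,3,4,5-tetramethoxyphenyl)prop-2-en-1-one | COc1cc(OC)c(/C(N)=C/C(=O)c2cc(OC)c(OC)c(OC)c2OC)c(OCc2ccccc2)c1OC
F4 | step 5 | 5,7,8-trimethoxy-2-phenyl-4H-1,3,2-benzodioxaborine | COc1cc(OC)c(OC)c2OB(c3ccccc3)OCc12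
F5 | step 5 | 2-(hydroxymethyl)-3,5,6-trimethoxyphenol | COc1cc(OC)c(OC)c(O)c1CO
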